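The vessel is closed and stirred and holds starting material, second substrate, partner and a little free catalyst. I want to know how much target stands in it at 8.0 d, and which single change gains the most.

| flask | starting material | second substrate | partner | free catalyst | temperature | remark | time |
|---|---|---|---|---|---|---|---|
| east | 1 M | 2 M | 0.70 M | 10 mM | −20 °C | the very flask that is asked about, followed so far |  |
| west | 1 M | 2 M | 0.70 M | 10 mM | −35 °C | run made earlier |  |
| flask | 1.0 M | 2.00 M | 0.700 M | 10 mM | −20 °C |  | 8.0 d |

- east (time / h: target / %, starting material / %): 30.0: 18.4, 75.6; 60.0: 18.2, 74.6; 96.0: 18.1, 74.9; 120: 17.7, 75.2; 144: 17.7, 76.2; 192: 17.1, 75.8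
- west (time / h: target / %, starting material / %): 60.0: 8.9, 78.6; 120: 8.6, 78.6; 192: 8.1, 79.0; 240: 9.3, 78.7; 288: 9.0, 79.5; 360: 8.6, 78.5

(each reading ± 0.5 percentage points)

- target that was removed still counts
- additions bring no volume worth counting

- maple: at 8.0 d add free catalyst, 100% of the amount charged, then wait 4.0 d
- cedar: at 8.0 d take out 90% of the target then present, then wait 4.0 d
- oak: change nothing and wait 4.0 d more
- birch: at 8.0 d add partner, 100% of the amount charged, then wait 4.0 d
- alder: at 8.0 d raise the temperature by 15 K, then wait 4.0 d

* target, in percent of the starting material first charged, at 8.0 d
* the remedy with the largest gain of target, or "none" below 2 percentage points (maple / cedar / oak / birch / alder / none)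
* target present, with what was taken out counted in, in percent of the starting material first charged, after cedar
* target present, with what was taken out counted in, in percent of the starting material first charged, after birch

In the east run the target reads flat from the first reading on, yet 75.8% of the starting material still stands at the last reading. I see two suspects: a catalyst that has died, or a reagent that has been spent, and these readings do not separate them. The partner is charged in the smallest amount, at 0.700 of the starting material, so it is my candidate for the limiting reagent. The east run has lost 24.2% of its starting material, which is less than the partner charged. So if the partner is gone, something else took the rest. I cannot read what, but the second substrate is charged at twice the starting material and is my candidate.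

I commit to the spent partner and write its balance. The mean of the east target readings over the partner charged gives 0.255: that is the target share, the target standing per partner charged. The colder west run, with the same charges, reads 0.125, half of that, so I carry the east share at the temperature of the east run. For this flask I expect 17.9% at 8.0 d. If the share holds, a second portion of partner should bring the same share again, 35.7% in total after birch, while I expect fresh catalyst to bring nothing.

The forecast reads the same plateau the other way. It gives 17.5% now, 17.5% after cedar and 17.5% after birch, and it chooses maple: “A fixed turnover number from a dying catalyst fits better, though the data cannot exclude equilibrium.” We part on birch and maple.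

The flask gives 18.1% at 8.0 d, and the best remedy is birch, which gains 18 percentage points and reaches 35.8%. Maple gains 0 points, and cedar reaches 22.3%.

    partner + catalyst intermediate B → free catalyst + second product (k = 41.7 M⁻¹ h⁻¹, Ea = 49.0 kJ mol⁻¹)
    starting material + free catalyst ⇌ catalyst intermediate A (K = 4.44 M⁻¹, k = 57.3 M⁻¹ h⁻¹, Ea = 41.0 kJ mol⁻¹, ΔH = 36.0 kJ mol⁻¹)
    target ⇌ isomer of the product (K = 0.350, k = 0.316 h⁻¹, Ea = 75.0 kJ mol⁻¹, ΔH = −46.0 kJ mol⁻¹)
    second substrate + free catalyst ⇌ catalyst intermediate B (K = 11.3 M⁻¹, k = 60.9 M⁻¹ h⁻¹, Ea = 62.0 kJ mol⁻¹, ΔH = −30.0 kJ mol⁻¹)
    partner + catalyst intermediate A → free catalyst + target (k = 148 M⁻¹ h⁻¹, Ea = 53.0 kJ mol⁻¹)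
    (constants at −20 °C)

In this flask the partner stands at 0% of its charge after 192 h, and half the turnover of its step with catalyst intermediate B is done by 1.49 h, far sooner than the 8.0 d of waiting. Of the charged partner, 65.2% stands as second product and 34.8% as target and isomer of the product. The target share 0.255 applied to the added partner gives 18 points beside the 18 points of birch. On the neighbour flask, the same recipe and time with 0.17 M of partner, it gives 4.34%, and that flask holds 4.77%.

The data are calculated for substances that don't exist.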